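I began with amounts, because one turn of the chain takes one reagent and one starting material and leaves one target, so the charges set a ceiling before any rate enters.

common to all: starting material 0.20 M; initiator 1.0 mM; time 15 h
- spring: reagent 0.0200 M
- dusk: reagent 0.0600 M
- summer: reagent 0.200 M
- midnight: reagent 0.500 M

    starting material ⇌ dormant form (K1 = 0.48, k1 = 0.41 h⁻¹)
    2 second chain carrier → ended chains A (k2 = 5 × 10⁷ L mol⁻¹ s⁻¹)
    starting material + second chain carrier → by-product + first chain carrier (k3 = 39000 L mol⁻¹ s⁻¹)
    reagent + target → over-reaction product (k4 = 2.4 L mol⁻¹ h⁻¹)
    starting material + initiating radical → capped initiator + first chain carrier (k5 = 6.8 × 10⁵ L mol⁻¹ s⁻¹)
    2 first chain carrier → ended chains B (k6 = 1.6 × 10⁸ L mol⁻¹ s⁻¹)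
    reagent + first chain carrier → target + second chain carrier (k7 = 5.5 × 10⁵ L mol⁻¹ s⁻¹)
    initiator → 2 initiating radical (k8 = 0.0017 h⁻¹)

- percent here means starting material units held: one ended chains B counts as two
- a step written with two of one species runs at k times the square of its concentration and takes two of it each time
- "hardly changes" means that all values lie within two and a half points (for a concentration: within two and a half percent of the largest)
- run time (spring): 15 h

* amount of target at the end, in percent of the starting material charged for spring, dusk, summer, midnight, in this order
* the shape of the row from first to last (falls, then rises / hardly changes / falls all the way / rises, then falls / rises all the way)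

I solved two extreme versions of this flask. In the first, the over-reaction step is absent, and target simply equals the smaller of the two charges: 10.0 % in spring, 30.0 % in dusk, and 100 % in summer and midnight alike. In the second, reagent holds its charge throughout, so target decays in a pseudo-first-order way, with a half-life of 14.4 h in spring, 1.44 h in summer and 0.578 h at midnight. I carried this target half-life under reagent, ln 2 divided by the over-reaction constant times [reagent], and held it against the run of 15 h.

The real flasks lie between these ends: the chain draws [reagent] down, and a lower [reagent] gives a longer half-life than the one at the charge. In spring the half-life is close to the run even at the charge, so I put target just under its ceiling, with dusk somewhat further under its own. At midnight the half-life at the charge is far shorter than the run. Even if every starting material unit passed through both steps, [reagent] would still stand at 0.100 M, which gives a half-life of 2.89 h, still shorter than the run. So I expected little target there. Summer is the flask I could not finish by hand: its reagent charge equals the starting material charge, so over-reaction takes reagent from the chain, and I committed only to a value well under its ceiling. My row therefore rose, then fell.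

The forecast gave 9.8 %, 27.9 %, 56 % and 3.5 %, a row that rises, then falls, and said of midnight that “reagent persists, so target is steadily destroyed”.

The simulation gave 9.85 %, 28.2 %, 54.2 % and 3.89 %, a row that rises, then falls. At midnight, reagent still stood at 23.0 % of its charge after 15.0 h, which puts the target half-life at 2.51 h, shorter than the run, and over-reaction product stood at 94.2 % against 3.89 % of target. In spring, the half-life at the charge was 14.4 h, but at 0.510 h the chain used reagent 88 times as fast as the over-reaction step did, and with reagent at 0 % after 15.0 h, over-reaction product stood at 0.0735 %.

The constants used here were set for the occasion; the flask was simulated.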